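**Retrosynthetic overview** (germacrane numbering: C1 ketone, C3 enol-ether carbon, C6 lactone carbinol, C8 ester carbinol, C10 quaternary carbon)

1. Last step: the ten-membered carbocycle and the 3(2H)-furanone are opened together. C3 is carbon monoxide, so C2–C3 and C3–C4 come from a carbonylative alkyne/vinyl iodide coupling and O–C3 from cycloisomerisation of the resulting hydroxy-ynone.
2. Before that: the trans α-methylene-γ-butyrolactone (C6–C7 bond, both stereocentres) from 2-alkoxycarbonyl-allylboration/lactonisation of a (Z)-β-iodoenal with a chiral allylboronate.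
3. The allylboronate comes from an ynoate (syn-hydroalumination, borylmethylation). C8 is set by an asymmetric aldol of a silyl ynone with an ynal, C10 by chelation-controlled MeMgBr addition, then esterification with (2R)-2-methylbutanoic acid (the target SMILES specifies the R acid).
4. Both aldehydes derive from 3,3-diethoxyprop-1-yne. Ring order: lactone ring first, then ten-membered ring and furanone ring in one operation.

Assumption: the ProPhenol antipode named in step 5 is the one that delivers the (4R)-aldol 10; should the sense be reversed, its enantiomer is used with no other change.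

**Step 1**
Reactants: 1 3,3-diethoxyprop-1-yne
Product: 3 4,4-diethoxybut-2-yn-1-ol, via bromomagnesium acetylide 2 (not isolated)
Conditions: EtMgBr, THF, 0 °C to rt; (CH2O)n, rt to 45 °C; then H2O
Reagents that add atoms: ethylmagnesium bromide `CC[Mg]Br`; formaldehyde (as paraformaldehyde) `C=O`
Why: The Grignard reagent deprotonates the terminal alkyne and the resulting alkynylmagnesium bromide adds to formaldehyde (acetylide hydroxymethylation), the acetal being inert to base, and no stereocentre is formed.

**Step 2**
Reactants: 3 4,4-diethoxybut-2-yn-1-ol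
Product: 5 (2Z)-4-hydroxy-3-iodobut-2-enal, via 4-hydroxybut-2-ynal 4 (not isolated)
Conditions: TsOH·H2O (cat.), acetone–H2O (4:1), rt; then NaI, AcOH, rt, dark
Reagents that add atoms: water `O`; sodium iodide `[Na+].[I-]`
Why: Acid-catalysed acetal hydrolysis unmasks the ynal, and HI made in the flask then adds in conjugate anti fashion (iodide to the β-carbon, proton to the α-carbon from the opposite side), which gives the (Z)-β-iodoenal with I cis to CHO under kinetic control (anti-hydroiodination of an ynal).

**Step 3**
Reactants: 1 3,3-diethoxyprop-1-yne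
Product: 7 methyl 4,4-diethoxybut-2-ynoate, via lithium acetylide 6 (not isolated)
Conditions: n-BuLi, THF, −78 °C; ClCO2Me, −78 to 0 °C
Reagents that add atoms: n-butyllithium `[Li]CCCC`; methyl chloroformate `COC(=O)Cl`
Why: Deprotonation with n-BuLi gives the lithium acetylide, which is acylated by the chloroformate to the alkynoate (acetylide carboxylation), the acetal being inert to base, and no stereocentre is formed.

**Step 4**
Reactants: 7 methyl 4,4-diethoxybut-2-ynoate
Product: 8 methyl 4-oxobut-2-ynoate
Conditions: HCO2H (neat), rt; volatiles removed, used at once as a THF solution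
Reagents that add atoms: formic acid `O=CO`
Why: Formolysis (acid-mediated transacetalisation to ethyl formate) frees the aldehyde without the aqueous base or nucleophiles that this electron-poor ynal would not survive, and no stereocentre is formed.

**Step 5**
Reactants: 8 methyl 4-oxobut-2-ynoate; 9 4-(trimethylsilyl)but-3-yn-2-one
Product: 10 methyl (4R)-4-hydroxy-6-oxo-8-(trimethylsilyl)octa-2,7-diynoate
Conditions: Et2Zn (20 mol %), (S,S)-ProPhenol (10 mol %), 4 Å MS, THF, 0 °C; 9 (3 equiv)
Reagents that add atoms: none
Why: Direct catalytic asymmetric aldol addition of a silyl-capped methyl ynone under dinuclear zinc–ProPhenol catalysis, in which the zinc enolate of 9 adds to the far more electrophilic aldehyde of 8 inside the chiral pocket and so sets C4 (the later C8) as R by catalyst control.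

**Step 6**
Reactants: 10 methyl (4R)-4-hydroxy-6-oxo-8-(trimethylsilyl)octa-2,7-diynoate
Product: 12 methyl (4R,6S)-4,6-dihydroxy-6-methyl-8-(trimethylsilyl)octa-2,7-diynoate, via bromomagnesium alkoxide 11 (not isolated)
Conditions: MeMgBr (2.5 equiv), CH2Cl2–Et2O, −78 °C; then H2O
Reagents that add atoms: methylmagnesium bromide `C[Mg]Br`
Why: Cram-chelate Grignard 1,2-addition in which the magnesium alkoxide and the ynone carbonyl form a six-membered chelate with the C4 chain pseudo-equatorial and methyl enters axially, so the new tertiary carbinol C6 (the later C10) is 1,3-syn to the C4 oxygen (S), while the ketone outcompetes the ester at −78 °C.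

**Step 7**
Reactants: 12 methyl (4R,6S)-4,6-dihydroxy-6-methyl-8-(trimethylsilyl)octa-2,7-diynoate; 13 (2R)-2-methylbutanoic acid
Product: 14 methyl (4R,6S)-6-hydroxy-6-methyl-4-{[(2R)-2-methylbutanoyl]oxy}-8-(trimethylsilyl)octa-2,7-diynoate
Conditions: DCC, DMAP (10 mol %), CH2Cl2, 0 °C
Reagents that add atoms: none
Why: Steglich esterification acylates the secondary propargylic hydroxyl selectively (the tertiary one is too hindered), keeps all stereocentres, and turns any minor C4 enantiomer from step 5 into a separable diastereomer.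

**Step 8**
Reactants: 14 methyl (4R,6S)-6-hydroxy-6-methyl-4-{[(2R)-2-methylbutanoyl]oxy}-8-(trimethylsilyl)octa-2,7-diynoate
Product: 16 methyl (2Z,4R,6S)-6-hydroxy-6-methyl-4-{[(2R)-2-methylbutanoyl]oxy}-2-[(4,4,5,5-tetramethyl-1,3,2-dioxaborolan-2-yl)methyl]-8-(trimethylsilyl)oct-2-en-7-ynoate, via vinylalane 15 (not isolated)
Conditions: i-Bu2AlH (2.1 equiv), HMPA, THF, 0 °C; ICH2Bpin, 0 °C to rt; H2O
Reagents that add atoms: diisobutylaluminium hydride `CC(C)C[AlH]CC(C)C`; 2-(iodomethyl)-4,4,5,5-tetramethyl-1,3,2-dioxaborolane `ICB1OC(C)(C)C(C)(C)O1`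
Why: Conjugate syn-hydroalumination of the ynoate by the HMPA-complexed aluminium hydride puts H on C3 and Al on C2 on the same side, and the alkenyl–aluminium bond is then homologated by the (iodomethyl)boronate through a boron ate complex and 1,2-shift (Matteson-type), which gives the allylboronate with the C4 chain cis to CO2Me with retention of olefin geometry, the silyl alkyne and the aliphatic ester being inert at 0 °C.

**Step 9**
Reactants: 16 the allylboronate of step 8; 5 (2Z)-4-hydroxy-3-iodobut-2-enal
Product: 18 (1R,3S)-3-hydroxy-1-{(2S,3R)-2-[(1Z)-3-hydroxy-2-iodoprop-1-en-1-yl]-4-methylidene-5-oxooxolan-3-yl}-3-methyl-5-(trimethylsilyl)pent-4-yn-1-yl (2R)-2-methylbutanoate, via borate ester 17 (not isolated)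
Conditions: Sc(OTf)3 (10 mol %), toluene, 0 °C to rt; then TsOH·H2O (10 mol %), rt
Reagents that add atoms: none
Why: Lewis acid-catalysed 2-alkoxycarbonyl-allylboration through a closed chair transition state followed by lactonisation of the borate, in which the fixed olefin geometry puts the C8 chain equatorial and gives the anti adduct and hence the trans lactone, and the aldehyde adds to the allyl face anti to the CH2 branch of the C8 stereocentre (C8–H eclipsing the olefin to avoid A(1,3) strain with CO2Me), which sets C6 and C7 as in the target.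

**Step 10**
Reactants: 18 the silyl alkyne lactone of step 9
Product: 19 (1R,3S)-3-hydroxy-1-{(2S,3R)-2-[(1Z)-3-hydroxy-2-iodoprop-1-en-1-yl]-4-methylidene-5-oxooxolan-3-yl}-3-methylpent-4-yn-1-yl (2R)-2-methylbutanoate
Conditions: AgNO3 (10 mol %), acetone–H2O (3:1), rt, dark
Reagents that add atoms: none
Why: Silver-catalysed protodesilylation of the alkynylsilane through a silver acetylide that water protonates, under neutral conditions that spare the α-methylene lactone, the vinyl iodide and every stereocentre.

**Step 11**
Reactants: 19 the iodo alkynol lactone of step 10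
Product: 21 CNP0307052.2, (6R,7R,8R,10S)-15-hydroxy-1-oxo-3,10-epoxygermacra-2,4(Z),11(13)-trien-12,6-olid-8-yl (2R)-2-methylbutanoate, via macrocyclic ynone 20 (not isolated)
Conditions: PdCl2(PPh3)2 (10 mol %), CuI (5 mol %), Et3N (5 equiv), CO (1 atm), THF, 0.002 M (slow addition of 19), 45 °C; then H2O (20 equiv), 45 °C, same flask
Reagents that add atoms: carbon monoxide `[C-]#[O+]`; water `O`
Why: Proposed new method: oxidative addition of zerovalent palladium into the vinyl iodide with retention, CO insertion to the acylpalladium and copper-assisted coupling with the tethered terminal alkyne (intramolecular carbonylative Sonogashira, the non-carbonylative closure being suppressed because it would need a nine-membered cyclic enyne) give the strained ten-membered 4-hydroxy-2-ynone 20, which under Et3N and water is hydrated at the alkyne carbon next to the carbinol (C1) and cyclodehydrates (tertiary OH onto the CO-derived carbonyl, loss of water) to the 3(2H)-furanone with release of ring strain, the closest known reactions being the intermolecular carbonylative coupling of aryl iodides with tertiary propargylic alcohols that ends in 3(2H)-furanones and carbonylative cross-coupling macrocyclisations, and no stereocentre is formed while the Z olefin is carried over.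

**Compound list**

1 | 3,3-diethoxyprop-1-yne | `C#CC(OCC)OCC` | starting material
2 | bromo(3,3-diethoxyprop-1-yn-1-yl)magnesium (bromomagnesium acetylide) | `Br[Mg]C#CC(OCC)OCC` | intermediate
3 | 4,4-diethoxybut-2-yn-1-ol | `OCC#CC(OCC)OCC` | intermediate
4 | 4-hydroxybut-2-ynal | `OCC#CC=O` | intermediate
5 | (2Z)-4-hydroxy-3-iodobut-2-enal | `O=C/C=C(\I)CO` | intermediate
6 | lithium 3,3-diethoxyprop-1-yn-1-ide (lithium acetylide) | `[Li]C#CC(OCC)OCC` | intermediate
7 | methyl 4,4-diethoxybut-2-ynoate | `CCOC(OCC)C#CC(=O)OC` | intermediate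
8 | methyl 4-oxobut-2-ynoate | `O=CC#CC(=O)OC` | intermediate
9 | 4-(trimethylsilyl)but-3-yn-2-one | `CC(=O)C#C[Si](C)(C)C` | starting material
10 | methyl (4R)-4-hydroxy-6-oxo-8-(trimethylsilyl)octa-2,7-diynoate | `COC(=O)C#C[C@H](O)CC(=O)C#C[Si](C)(C)C` | intermediate
11 | bromomagnesium alkoxide of 10 | `COC(=O)C#C[C@H](O[Mg]Br)CC(=O)C#C[Si](C)(C)C` | intermediate
12 | methyl (4R,6S)-4,6-dihydroxy-6-methyl-8-(trimethylsilyl)octa-2,7-diynoate | `COC(=O)C#C[C@H](O)C[C@](C)(O)C#C[Si](C)(C)C` | intermediate
13 | (2R)-2-methylbutanoic acid | `CC[C@@H](C)C(=O)O` | starting material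
14 | methyl (4R,6S)-6-hydroxy-6-methyl-4-{[(2R)-2-methylbutanoyl]oxy}-8-(trimethylsilyl)octa-2,7-diynoate | `COC(=O)C#C[C@H](OC(=O)[C@H](C)CC)C[C@](C)(O)C#C[Si](C)(C)C` | intermediate
15 | vinylalane: 2-(diisobutylalumino) enoate from 14, H and Al cis, tertiary alcohol as its diisobutylaluminium alkoxide | `COC(=O)/C(=C\[C@H](OC(=O)[C@H](C)CC)C[C@](C)(O[Al](CC(C)C)CC(C)C)C#C[Si](C)(C)C)[Al](CC(C)C)CC(C)C` | intermediate
16 | methyl (2Z,4R,6S)-6-hydroxy-6-methyl-4-{[(2R)-2-methylbutanoyl]oxy}-2-[(pinacolboryl)methyl]-8-(trimethylsilyl)oct-2-en-7-ynoate | `COC(=O)/C(CB1OC(C)(C)C(C)(C)O1)=C\[C@H](OC(=O)[C@H](C)CC)C[C@](C)(O)C#C[Si](C)(C)C` | intermediate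
17 | borate ester: open-chain anti allylboration adduct of 16 and 5, C6–O–Bpin, methyl 2-methylidene ester | `COC(=O)C(=C)[C@@H]([C@H](OB1OC(C)(C)C(C)(C)O1)/C=C(\I)CO)[C@H](OC(=O)[C@H](C)CC)C[C@](C)(O)C#C[Si](C)(C)C` | intermediate
18 | trans α-methylene-γ-butyrolactone with (Z)-iodoalkenyl arm at C6 and silyl alkynol ester arm at C7 (full name in step 9) | `C=C1C(=O)O[C@H](/C=C(\I)CO)[C@H]1[C@H](OC(=O)[C@H](C)CC)C[C@](C)(O)C#C[Si](C)(C)C` | intermediate
19 | desilylated lactone, terminal alkyne (full name in step 10) | `C=C1C(=O)O[C@H](/C=C(\I)CO)[C@H]1[C@H](OC(=O)[C@H](C)CC)C[C@](C)(O)C#C` | intermediate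
20 | macrocyclic ynone: ten-membered ring C1–C10 with C1≡C2, C3 ketone, (Z)-C4=C5, trans lactone at C6/C7, free C10–OH | `C=C1C(=O)O[C@@H]2/C=C(/CO)C(=O)C#C[C@@](C)(O)C[C@@H](OC(=O)[C@H](C)CC)[C@@H]12` | intermediate
21 | CNP0307052.2 | `C=C1C(=O)O[C@@H]2/C=C(/CO)C3=CC(=O)[C@](C)(C[C@@H](OC(=O)[C@H](C)CC)[C@@H]12)O3` | target

**Step count and risks**

Total: 11 steps. Longest linear sequence: 9 steps (steps 3 to 11); the iodoenal branch (steps 1 and 2) joins at step 9.

Most likely to fail: step 11, step 8 and step 5.

Step 11. The ten-membered ynone 20 is strained, and the acylpalladium can be diverted by water or by Heck-type addition to the methylene lactone. The fallback makes the furanone first, without strain, and closes the carbocycle at C6–C7 instead. It sets out from 16 and 5. AgNO3 in aqueous acetone removes the silyl group of 16 to give the terminal alkyne boronate F1. F1, 5 and CO are then coupled under the conditions of step 11 at normal concentration to give the open-chain furanone enal boronate F2; the ester-deactivated allylboronate does not add to the aldehyde at 45 °C without a Lewis acid. Sc(OTf)3 in toluene at 0.002 M, then TsOH, closes the ten-membered ring by intramolecular allylboration with lactonisation and comes back to the route at 21. The facial sense of that ring closure relative to C8 would have to be checked.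

Step 8. The aluminium hydride may attack the propargylic ester, or the alkenylalane may not transfer cleanly to boron. The fallback builds the same bond by cross-coupling and sets out from 14. Bu3SnH with Pd(PPh3)4 in THF at 0 °C adds H and tin syn across the ynoate (tin at C2) to give the α-stannyl enoate F3. I2 in CH2Cl2 exchanges tin for iodine with retention to give the α-iodo enoate F4. Negishi coupling of F4 with IZnCH2Bpin under Pd(PPh3)4 comes back at 16.

Step 5. The ynal 8 is a strong Michael acceptor and an untested acceptor for the zinc catalyst, so yield or ee may be poor. The fallback replaces the direct aldol by a Mukaiyama aldol and sets out from 9. Me3SiOTf and Et3N in CH2Cl2 give the silyl enol ether F5. Addition of F5 to 8 promoted by SiCl4 with a catalytic chiral bisphosphoramide at −78 °C, followed by aqueous work-up, comes back at 10.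

**Further compounds**

F1 | step 11 | methyl (2Z,4R,6S)-6-hydroxy-6-methyl-4-{[(2R)-2-methylbutanoyl]oxy}-2-[(pinacolboryl)methyl]oct-2-en-7-ynoate | `COC(=O)/C(CB1OC(C)(C)C(C)(C)O1)=C\[C@H](OC(=O)[C@H](C)CC)C[C@](C)(O)C#C`
F2 | step 11 | open-chain furanone enal boronate: (2S)-2-methyl-3(2H)-furanone with the (Z)-1-(hydroxymethyl)-3-oxoprop-1-enyl group at C5 and the (2R)-2-acyloxy-4-(methoxycarbonyl)-5-(pinacolboryl)pent-3-enyl chain at C2 | `O=C/C=C(/CO)C1=CC(=O)[C@](C)(C[C@@H](OC(=O)[C@H](C)CC)/C=C(\C(=O)OC)CB2OC(C)(C)C(C)(C)O2)O1`
F3 | step 8 | methyl (2E,4R,6S)-6-hydroxy-6-methyl-4-{[(2R)-2-methylbutanoyl]oxy}-2-(tributylstannyl)-8-(trimethylsilyl)oct-2-en-7-ynoate | `COC(=O)/C(=C\[C@H](OC(=O)[C@H](C)CC)C[C@](C)(O)C#C[Si](C)(C)C)[Sn](CCCC)(CCCC)CCCC`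
F4 | step 8 | methyl (2E,4R,6S)-6-hydroxy-2-iodo-6-methyl-4-{[(2R)-2-methylbutanoyl]oxy}-8-(trimethylsilyl)oct-2-en-7-ynoate | `COC(=O)/C(I)=C\[C@H](OC(=O)[C@H](C)CC)C[C@](C)(O)C#C[Si](C)(C)C`
F5 | step 5 | 2-(trimethylsilyloxy)-4-(trimethylsilyl)but-1-en-3-yne | `C=C(O[Si](C)(C)C)C#C[Si](C)(C)C`
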